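**Strategy.** The route rests on disconnecting C2–C3 of ring C of the upper flavan unit. The precursor is open-chain: a (Z)-enol gallate (future C3=C4, already carrying the 3-O-galloyl group) sits ortho to an acylal oxygen (future O1) on phloroglucinol ring A. Acid ionisation gives an O1=C2 oxocarbenium ion stabilised by catechol ring B, and an asymmetric Prins cyclisation closes ring C through C2–C3, setting C2, C3 and C4 in one operation. The step exploits ring A, whose three oxygens stabilise the C4 cation formed. Pivalate return gives a 4β-acyloxy electrophile, which is then joined to C6 of a C8-bromo-blocked epicatechin gallate derived from (−)-epicatechin.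

Key step: step 8

Assumption: the chiral acid in step 8 is taken to be whichever antipode gives the (2R) series; the sense of induction is a matter of catalyst screening.

Step 1
Reactants: 1 (−)-epicatechin
Product: 2 5,7,3',4'-tetra-O-benzyl-(−)-epicatechin (2R,3R)
Conditions: BnBr (4.4 equiv), K2CO3, DMF, −10 °C to rt
Reagents that add atoms: benzyl bromide, BrCc1ccccc1
Why: Williamson etherification of the four phenols under mild carbonate conditions should leave the far less acidic secondary 3-hydroxyl free and the C2/C3 stereocentres untouched.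

Step 2
Reactants: 2 5,7,3',4'-tetra-O-benzyl-(−)-epicatechin; 3 3,4,5-tris(benzyloxy)benzoic acid
Product: 4 5,7,3',4'-tetra-O-benzyl-(−)-epicatechin 3-O-(3,4,5-tri-O-benzyl)gallate (2R,3R)
Conditions: DCC, DMAP (cat.), CH2Cl2, 0 °C to rt
Reagents that add atoms: none
Why: Steglich esterification acylates the 3-hydroxyl at oxygen, so the C3 configuration is retained and the protected gallate is installed without touching the benzyl ethers.

Step 3
Reactants: 4 5,7,3',4'-tetra-O-benzyl-(−)-epicatechin 3-O-(3,4,5-tri-O-benzyl)gallate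
Product: 5 8-bromo-5,7,3',4'-tetra-O-benzyl-(−)-epicatechin 3-O-(3,4,5-tri-O-benzyl)gallate (2R,3R)
Conditions: NBS (1.05 equiv), CH2Cl2, −78 to −20 °C
Reagents that add atoms: N-bromosuccinimide, O=C1CCC(=O)N1Br
Why: Electrophilic aromatic bromination should occur on ring A, the most electron-rich arene, and at C8 rather than at C6, which is flanked by two benzyloxy groups; the bromine blocks C8 for step 10.

Step 4
Reactants: 6 2,4,6-trihydroxybenzaldehyde
Product: 7 2,4-bis(benzyloxy)-6-hydroxybenzaldehyde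
Conditions: BnBr (2.1 equiv), K2CO3 (2.2 equiv), DMF, rt
Reagents that add atoms: benzyl bromide, BrCc1ccccc1
Why: Regioselective Williamson etherification; after the para and one ortho hydroxyl have reacted, the remaining ortho hydroxyl is hydrogen-bonded to the aldehyde and is the least nucleophilic.

Step 5
Reactants: 7 2,4-bis(benzyloxy)-6-hydroxybenzaldehyde; 8 3,4-bis(benzyloxy)benzaldehyde
Product: 10 [3,4-bis(benzyloxy)phenyl][3,5-bis(benzyloxy)-2-formylphenoxy]methyl 2,2-dimethylpropanoate (racemic at the acylal carbon), via α-chlorobenzyl pivalate 9 (not isolated)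
Conditions: 8, PivCl, ZnCl2 (cat.), CH2Cl2, 0 °C to rt; then 7, NaH, THF/DMF, 0 °C
Reagents that add atoms: pivaloyl chloride, CC(C)(C)C(=O)Cl
Why: Lewis-acid-catalysed addition of the acyl chloride across the aldehyde C=O gives the α-chloroalkyl ester, which O-alkylates the sodium phenoxide in the way acyloxymethyl chlorides do (the hindered pivaloyl carbonyl is spared); the acylal carbon is formed racemic and is erased in step 8.

Step 6
Reactants: 10 [3,4-bis(benzyloxy)phenyl][3,5-bis(benzyloxy)-2-formylphenoxy]methyl 2,2-dimethylpropanoate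
Product: 11 [3,4-bis(benzyloxy)phenyl][3,5-bis(benzyloxy)-2-ethynylphenoxy]methyl 2,2-dimethylpropanoate (racemic at the acylal carbon)
Conditions: TMSCHN2, LiN(iPr)2, THF, −78 °C to rt
Reagents that add atoms: (trimethylsilyl)diazomethane, C[Si](C)(C)C=[N+]=[N-]
Why: Colvin rearrangement (addition of lithiated trimethylsilyldiazomethane to the aldehyde, Peterson elimination, 1,2-hydrogen shift of the alkylidene carbene) gives the terminal alkyne under non-nucleophilic, methanol-free conditions that the pivalate acylal should survive.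

Step 7
Reactants: 11 [3,4-bis(benzyloxy)phenyl][3,5-bis(benzyloxy)-2-ethynylphenoxy]methyl 2,2-dimethylpropanoate; 3 3,4,5-tris(benzyloxy)benzoic acid
Product: 12 (Z)-2-{2,4-bis(benzyloxy)-6-[(3,4-bis(benzyloxy)phenyl)(pivaloyloxy)methoxy]phenyl}ethenyl 3,4,5-tris(benzyloxy)benzoate
Conditions: Ru(methallyl)2(dppb) (2 mol%), toluene, 50 °C
Reagents that add atoms: none
Why: Ruthenium-vinylidene-mediated anti-Markovnikov addition of the carboxylic acid to the terminal alkyne should give the (Z)-enol ester, installing the gallate on the future C3 oxygen and the olefin geometry needed in step 8 without added base or strong acid.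

Step 8
Reactants: 12 (Z)-2-{2,4-bis(benzyloxy)-6-[(3,4-bis(benzyloxy)phenyl)(pivaloyloxy)methoxy]phenyl}ethenyl 3,4,5-tris(benzyloxy)benzoate
Product: 13 4β-pivaloyloxy-5,7,3',4'-tetra-O-benzyl-(−)-epicatechin 3-O-(3,4,5-tri-O-benzyl)gallate (2R,3S,4S; 2,3-cis, 3,4-trans)
Conditions: imidodiphosphorimidate (confined chiral Brønsted acid, 5 mol%; enantiomer selected for the (2R) series), CHCl3, −50 °C
Reagents that add atoms: none
Why: Proposed new method: the chiral acid protonates the pivaloyl carbonyl of the acylal and expels pivalic acid (the aryloxy group is by far the poorer leaving group), giving the O1=C2 oxocarbenium ion, stabilised by the 3,4-bis(benzyloxy)phenyl ring B, as a contact ion pair with the chiral anion; C3 of the (Z)-enol gallate attacks C2, and the resulting C4 cation, stabilised by the trioxygenated ring A and by the neighbouring galloyl carbonyl as a 1,3-dioxolan-2-ylium ion, is captured by the liberated pivalic acid, so that the net change is a ring-closing 1,3-acyloxy transposition. The closest known reaction types are the Brønsted-acid-catalysed asymmetric Prins cyclisation with confined imidodiphosphorimidates and the Lewis-acid Prins cyclisation of α-acyloxy ethers; new are the aryl oxocarbenium ion and the use of an enol ester through its oxygen-bearing carbon. Ring C closes in the 6-endo-trig mode through a chair-like transition state. The absolute configuration at C2 and C3 is set by the chiral counter-anion, the 2,3-cis relation by the (Z)-olefin geometry (equatorial aryl on the (E)-oxocarbenium ion, axial acyloxy group), and C4 by opening of the cis-fused dioxolanylium ion anti to the C3 oxygen (4β). The step needs attack through C3 rather than C4 (6-endo over 5-exo), which the substrate secures because only C3 attack leads to the phloroglucinol-stabilised benzylic cation whereas C4 attack would give a poorly stabilised α-acyloxy cation, and it needs a slow uncatalysed background, which the weakly ionising pivalate acylal should provide.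

Step 9
Reactants: 13 4β-pivaloyloxy-5,7,3',4'-tetra-O-benzyl-(−)-epicatechin 3-O-(3,4,5-tri-O-benzyl)gallate
Product: 14 8-bromo-4β-pivaloyloxy-5,7,3',4'-tetra-O-benzyl-(−)-epicatechin 3-O-(3,4,5-tri-O-benzyl)gallate (2R,3S,4S)
Conditions: NBS (1.05 equiv), CH2Cl2, −78 to −30 °C
Reagents that add atoms: N-bromosuccinimide, O=C1CCC(=O)N1Br
Why: The same ring-A-selective electrophilic bromination at C8 as in step 3 caps the most nucleophilic position of the electrophile, so that it should not condense with itself in step 10.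

Step 10
Reactants: 14 8-bromo-4β-pivaloyloxy-5,7,3',4'-tetra-O-benzyl-(−)-epicatechin 3-O-(3,4,5-tri-O-benzyl)gallate; 5 8-bromo-5,7,3',4'-tetra-O-benzyl-(−)-epicatechin 3-O-(3,4,5-tri-O-benzyl)gallate (3 equiv)
Product: 15 [8-bromo-5,7,3',4'-tetra-O-benzyl-epicatechin 3-O-(3,4,5-tri-O-benzyl)gallate]-(4β→6)-[8-bromo-5,7,3',4'-tetra-O-benzyl-epicatechin 3-O-(3,4,5-tri-O-benzyl)gallate]
Conditions: TMSOTf (0.5 equiv), CH2Cl2, −78 to −40 °C
Reagents that add atoms: none
Why: Lewis-acid ionisation of the 4-pivalate gives the flavan C4 cation, held on the α-face as a dioxolanylium ion by the 3-O-galloyl group, and Friedel–Crafts attack from the β-face by C6 of 5 (C8 is blocked by bromine) should give the 4β→6, 3,4-trans interflavan bond, with excess 5 suppressing self-condensation.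

Step 11
Reactants: 15 [8-bromo-5,7,3',4'-tetra-O-benzyl-epicatechin 3-O-(3,4,5-tri-O-benzyl)gallate]-(4β→6)-[8-bromo-5,7,3',4'-tetra-O-benzyl-epicatechin 3-O-(3,4,5-tri-O-benzyl)gallate]
Product: 16 procyanidin B-5 3,3'-di-O-gallate
Conditions: H2 (1 atm), Pd(OH)2/C, Et3N (2.5 equiv), THF/MeOH/H2O, rt
Reagents that add atoms: none
Why: Catalytic hydrogenolysis should remove the fourteen benzyl ethers and both aryl bromides in one operation, leaving the gallate esters, the interflavan bond and all stereocentres untouched.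

**Compound list**

1 | (−)-epicatechin (2R,3R) | O[C@@H]1Cc2c(O)cc(O)cc2O[C@@H]1c1ccc(O)c(O)c1 | starting material
2 | 5,7,3',4'-tetra-O-benzyl-(−)-epicatechin (2R,3R) | O[C@@H]1Cc2c(OCc3ccccc3)cc(OCc3ccccc3)cc2O[C@@H]1c1ccc(OCc2ccccc2)c(OCc2ccccc2)c1 | intermediate
3 | 3,4,5-tris(benzyloxy)benzoic acid | OC(=O)c1cc(OCc2ccccc2)c(OCc2ccccc2)c(OCc2ccccc2)c1 | starting material
4 | 5,7,3',4'-tetra-O-benzyl-(−)-epicatechin 3-O-(3,4,5-tri-O-benzyl)gallate (2R,3R) | O=C(O[C@@H]1Cc2c(OCc3ccccc3)cc(OCc3ccccc3)cc2O[C@@H]1c1ccc(OCc2ccccc2)c(OCc2ccccc2)c1)c1cc(OCc2ccccc2)c(OCc2ccccc2)c(OCc2ccccc2)c1 | intermediate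
5 | 8-bromo-5,7,3',4'-tetra-O-benzyl-(−)-epicatechin 3-O-(3,4,5-tri-O-benzyl)gallate (2R,3R) | O=C(O[C@@H]1Cc2c(OCc3ccccc3)cc(OCc3ccccc3)c(Br)c2O[C@@H]1c1ccc(OCc2ccccc2)c(OCc2ccccc2)c1)c1cc(OCc2ccccc2)c(OCc2ccccc2)c(OCc2ccccc2)c1 | intermediate
6 | 2,4,6-trihydroxybenzaldehyde | O=Cc1c(O)cc(O)cc1O | starting material
7 | 2,4-bis(benzyloxy)-6-hydroxybenzaldehyde | O=Cc1c(O)cc(OCc2ccccc2)cc1OCc1ccccc1 | intermediate
8 | 3,4-bis(benzyloxy)benzaldehyde | O=Cc1ccc(OCc2ccccc2)c(OCc2ccccc2)c1 | starting material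
9 | chloro[3,4-bis(benzyloxy)phenyl]methyl 2,2-dimethylpropanoate (racemic) | CC(C)(C)C(=O)OC(Cl)c1ccc(OCc2ccccc2)c(OCc2ccccc2)c1 | intermediate
10 | [3,4-bis(benzyloxy)phenyl][3,5-bis(benzyloxy)-2-formylphenoxy]methyl 2,2-dimethylpropanoate (racemic at the acylal carbon) | O=Cc1c(OC(OC(=O)C(C)(C)C)c2ccc(OCc3ccccc3)c(OCc3ccccc3)c2)cc(OCc2ccccc2)cc1OCc1ccccc1 | intermediate
11 | [3,4-bis(benzyloxy)phenyl][3,5-bis(benzyloxy)-2-ethynylphenoxy]methyl 2,2-dimethylpropanoate (racemic at the acylal carbon) | C#Cc1c(OC(OC(=O)C(C)(C)C)c2ccc(OCc3ccccc3)c(OCc3ccccc3)c2)cc(OCc2ccccc2)cc1OCc1ccccc1 | intermediate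
12 | (Z)-2-{2,4-bis(benzyloxy)-6-[(3,4-bis(benzyloxy)phenyl)(pivaloyloxy)methoxy]phenyl}ethenyl 3,4,5-tris(benzyloxy)benzoate (Z olefin; racemic at the acylal carbon) | O=C(O/C=C\c1c(OC(OC(=O)C(C)(C)C)c2ccc(OCc3ccccc3)c(OCc3ccccc3)c2)cc(OCc2ccccc2)cc1OCc1ccccc1)c1cc(OCc2ccccc2)c(OCc2ccccc2)c(OCc2ccccc2)c1 | intermediate
13 | 4β-pivaloyloxy-5,7,3',4'-tetra-O-benzyl-(−)-epicatechin 3-O-(3,4,5-tri-O-benzyl)gallate (2R,3S,4S; 2,3-cis, 3,4-trans) | O=C(O[C@@H]1[C@@H](OC(=O)C(C)(C)C)c2c(OCc3ccccc3)cc(OCc3ccccc3)cc2O[C@@H]1c1ccc(OCc2ccccc2)c(OCc2ccccc2)c1)c1cc(OCc2ccccc2)c(OCc2ccccc2)c(OCc2ccccc2)c1 | intermediate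
14 | 8-bromo-4β-pivaloyloxy-5,7,3',4'-tetra-O-benzyl-(−)-epicatechin 3-O-(3,4,5-tri-O-benzyl)gallate (2R,3S,4S) | O=C(O[C@@H]1[C@@H](OC(=O)C(C)(C)C)c2c(OCc3ccccc3)cc(OCc3ccccc3)c(Br)c2O[C@@H]1c1ccc(OCc2ccccc2)c(OCc2ccccc2)c1)c1cc(OCc2ccccc2)c(OCc2ccccc2)c(OCc2ccccc2)c1 | intermediate
15 | [8-bromo-5,7,3',4'-tetra-O-benzyl-epicatechin 3-O-(3,4,5-tri-O-benzyl)gallate]-(4β→6)-[8-bromo-5,7,3',4'-tetra-O-benzyl-epicatechin 3-O-(3,4,5-tri-O-benzyl)gallate], all stereocentres as in the target | O=C(O[C@@H]1[C@@H](c2c(OCc3ccccc3)c(Br)c3c(c2OCc2ccccc2)C[C@@H](OC(=O)c2cc(OCc4ccccc4)c(OCc4ccccc4)c(OCc4ccccc4)c2)[C@@H](c2ccc(OCc4ccccc4)c(OCc4ccccc4)c2)O3)c2c(OCc3ccccc3)cc(OCc3ccccc3)c(Br)c2O[C@@H]1c1ccc(OCc2ccccc2)c(OCc2ccccc2)c1)c1cc(OCc2ccccc2)c(OCc2ccccc2)c(OCc2ccccc2)c1 | intermediate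
16 | procyanidin B-5 3,3'-di-O-gallate, epicatechin 3-O-gallate-(4β→6)-epicatechin 3-O-gallate | O=C(O[C@@H]1[C@@H](c2c(O)cc3c(c2O)C[C@@H](OC(=O)c2cc(O)c(O)c(O)c2)[C@@H](c2ccc(O)c(O)c2)O3)c2c(O)cc(O)cc2O[C@@H]1c1ccc(O)c(O)c1)c1cc(O)c(O)c(O)c1 | target

**Step count and risks**

Total step count: 11. Longest linear sequence: 8 steps (6 to 16 through steps 4, 5, 6, 7, 8, 9, 10 and 11).

The three steps most likely to fail:

Step 8 (key step, new method). The acylal may ionise without effective ion pairing, so that an uncatalysed racemic closure competes. The enol ester may instead attack through C4 (5-exo closure). The C4 cation may eliminate to the flav-3-ene or alkylate ring A of another molecule before pivalate returns. The fallback uses the chiral pool and known chemistry. It sets out from 4: benzylic oxidation at C4 with DDQ in CH2Cl2/MeOH at rt should give 4β-methoxy-5,7,3',4'-tetra-O-benzyl-(−)-epicatechin 3-O-(3,4,5-tri-O-benzyl)gallate F1, whose C2 and C3 come from natural epicatechin. Bromination with NBS under the conditions of step 9 should then give 8-bromo-4β-methoxy-5,7,3',4'-tetra-O-benzyl-(−)-epicatechin 3-O-(3,4,5-tri-O-benzyl)gallate F2. F2 is coupled with 5 under the conditions of step 10, with methanol leaving in place of pivalic acid, and the route is rejoined at 15.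

Step 7. (Z)-Selectivity may erode, or Markovnikov addition may occur, with the di-ortho-substituted arylalkyne. Carboxylate exchange or loss of the acylal in warm carboxylic acid is the other danger. The fallback sets out from 11: rhodium-catalysed trans-hydroboration with pinacolborane ([Rh(cod)Cl]2, PiPr3, Et3N, cyclohexane, rt) should give [3,4-bis(benzyloxy)phenyl]{3,5-bis(benzyloxy)-2-[(Z)-2-(4,4,5,5-tetramethyl-1,3,2-dioxaborolan-2-yl)ethenyl]phenoxy}methyl 2,2-dimethylpropanoate F3. A Chan–Lam-type copper-catalysed C–O coupling of F3 with acid 3 (Cu(OAc)2 (20 mol%), Et3N, 4 Å molecular sieves, O2, CH2Cl2, rt) then returns to 12 with retention of the olefin geometry and without warm free acid.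

Step 10. Attack at the hindered, bromine-deactivated C6 of 5 may be slow, so that elimination of the C4 cation or residual self-condensation of 14 takes over. The fallback sets out from 14 and replaces the protected nucleophile by a free phloroglucinol ring. Hydrogenolysis of 4 (H2, Pd(OH)2/C, THF/MeOH, rt) should give unprotected (−)-epicatechin 3-O-gallate F4. Condensation of 14 with an excess of F4 (BF3·OEt2 (0.3 equiv), THF/CH2Cl2, 0 °C) is the classical acid-mediated capture of a flavan C4 cation by a free phloroglucinol ring, and should give the 4β→8 and 4β→6 adducts. The 4β→6 isomer, [8-bromo-5,7,3',4'-tetra-O-benzyl-epicatechin 3-O-(3,4,5-tri-O-benzyl)gallate]-(4β→6)-(−)-epicatechin 3-O-gallate F5, is separated by chromatography (Sephadex LH-20, then reversed phase). Hydrogenolysis under the conditions of step 11 rejoins the route at 16.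

**Further compounds**

F1 | step 8 | 4β-methoxy-5,7,3',4'-tetra-O-benzyl-(−)-epicatechin 3-O-(3,4,5-tri-O-benzyl)gallate (2R,3R,4S) | O=C(O[C@@H]1[C@@H](OC)c2c(OCc3ccccc3)cc(OCc3ccccc3)cc2O[C@@H]1c1ccc(OCc2ccccc2)c(OCc2ccccc2)c1)c1cc(OCc2ccccc2)c(OCc2ccccc2)c(OCc2ccccc2)c1
F2 | step 8 | 8-bromo-4β-methoxy-5,7,3',4'-tetra-O-benzyl-(−)-epicatechin 3-O-(3,4,5-tri-O-benzyl)gallate (2R,3R,4S) | O=C(O[C@@H]1[C@@H](OC)c2c(OCc3ccccc3)cc(OCc3ccccc3)c(Br)c2O[C@@H]1c1ccc(OCc2ccccc2)c(OCc2ccccc2)c1)c1cc(OCc2ccccc2)c(OCc2ccccc2)c(OCc2ccccc2)c1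
F3 | step 7 | [3,4-bis(benzyloxy)phenyl]{3,5-bis(benzyloxy)-2-[(Z)-2-(4,4,5,5-tetramethyl-1,3,2-dioxaborolan-2-yl)ethenyl]phenoxy}methyl 2,2-dimethylpropanoate | CC1(C)OB(/C=C\c2c(OC(OC(=O)C(C)(C)C)c3ccc(OCc4ccccc4)c(OCc4ccccc4)c3)cc(OCc3ccccc3)cc2OCc2ccccc2)OC1(C)C
F4 | step 10 | (−)-epicatechin 3-O-gallate (2R,3R) | O=C(O[C@@H]1Cc2c(O)cc(O)cc2O[C@@H]1c1ccc(O)c(O)c1)c1cc(O)c(O)c(O)c1
F5 | step 10 | [8-bromo-5,7,3',4'-tetra-O-benzyl-epicatechin 3-O-(3,4,5-tri-O-benzyl)gallate]-(4β→6)-(−)-epicatechin 3-O-gallate | O=C(O[C@@H]1[C@@H](c2c(O)cc3c(c2O)C[C@@H](OC(=O)c2cc(O)c(O)c(O)c2)[C@@H](c2ccc(O)c(O)c2)O3)c2c(OCc3ccccc3)cc(OCc3ccccc3)c(Br)c2O[C@@H]1c1ccc(OCc2ccccc2)c(OCc2ccccc2)c1)c1cc(OCc2ccccc2)c(OCc2ccccc2)c(OCc2ccccc2)c1
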